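**Strategy**

Everything rests on cutting ring A at the C4a–C5 bond. Ring A (C4a, C5, C6, C7, C8, C8a) is a phloroglucinol with oxygens on C5, C7 and C8a, joined to C4 through C4a; this alternating pattern lets the ring be unfolded into a ketide chain. The key step refolds it: a magnesium-chelated Claisen condensation in which C4a attacks the C5 ester, followed by aromatisation, delivers the complete 5,7-dihydroxy-6-prenylflavanone in one operation. Its precursor is a (2S)-2-aryl-2,3-dihydropyran-4-one in which O1 already sits on C8a and whose side chain C8–C7–C6–C5 is a prenylated beta-keto methyl ester. The C4 carbonyl is removed afterwards and both phenols are methylated.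

Key step: step 7

Remark (assumption): the (S,S)-configured ruthenium catalyst of step 3 is taken to give the (S)-carbinol, as it does with simple aryl ketones; should the sense be opposite, the (R,R)-catalyst is used.

Design note: flavan numbering (O1, C2 to C8a) is used for all intermediates. The precursor keeps a methyl ester so that leaving group and base are the same alkoxide, and its C6 centre is carried as a mixture because it becomes aromatic. The precursor is assembled so that, once the dihydropyranone ring exists, no strong base is used before the key step.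

**Route**

Step 1
Reactants: 1 dimethyl malonate; 2 prenyl bromide (1-bromo-3-methylbut-2-ene)
Product: 3 dimethyl 2-(3-methylbut-2-en-1-yl)malonate
Conditions: NaOMe (1.0 equiv), MeOH, 1 in excess (1.5 equiv), 0 °C to 60 °C
Reagents that add atoms: none
Why: Malonic ester alkylation, an SN2 reaction of the malonate enolate at the primary allylic carbon that should give the linear prenyl group, with the excess of 1 holding back dialkylation.

Step 2
Reactants: 3 dimethyl 2-(3-methylbut-2-en-1-yl)malonate
Product: 4 potassium methyl 2-(3-methylbut-2-en-1-yl)malonate (racemic)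
Conditions: KOH (1.0 equiv), MeOH, 0 °C to rt; evaporate, triturate with ether
Reagents that add atoms: potassium hydroxide, [K+].[OH-]
Why: Monosaponification of a malonic diester, which should stop after one ester because the carboxylate formed deactivates the second one.

Step 3
Reactants: 5 methyl 3-(4-methoxyphenyl)-3-oxopropanoate
Product: 6 methyl (3S)-3-hydroxy-3-(4-methoxyphenyl)propanoate
Conditions: RuCl[(S,S)-TsDPEN](p-cymene) (1 mol%), HCO2H–Et3N (5:2), DMF, 30 °C
Reagents that add atoms: none
Why: Noyori asymmetric transfer hydrogenation of an aryl ketone, in which the chiral diamine ligand and the aryl/arene contact fix the face that receives hydride, so the carbinol carbon (the later C2) should be set as S by the catalyst.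

Step 4
Reactants: 6 methyl (3S)-3-hydroxy-3-(4-methoxyphenyl)propanoate; 7 allyl acetoacetate (prop-2-en-1-yl 3-oxobutanoate)
Product: 9 prop-2-en-1-yl 2-[(2S)-2-(4-methoxyphenyl)-4-oxo-3,4-dihydro-2H-pyran-6-yl]acetate, via open-chain hydroxy diketo ester 8 (not isolated)
Conditions: 7 (4 equiv), NaH then n-BuLi, THF, 0 °C; add 6, −40 to 0 °C; 1 M HCl; then TsOH·H2O (cat.), CH2Cl2, 0 °C to rt
Reagents that add atoms: none
Why: Claisen acylation of the acetoacetate dianion (Weiler dianion) at its terminal carbon by the ester of 6, whose hydroxyl is carried as the alkoxide, should give 8, and acid then closes the C2 hydroxyl onto the C8a ketone and dehydrates the hemiketal to the vinylogous ester (cyclodehydration of a delta-hydroxy beta-diketone) without touching C2.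

Step 5
Reactants: 9 prop-2-en-1-yl 2-[(2S)-2-(4-methoxyphenyl)-4-oxo-3,4-dihydro-2H-pyran-6-yl]acetate
Product: 10 2-[(2S)-2-(4-methoxyphenyl)-4-oxo-3,4-dihydro-2H-pyran-6-yl]acetic acid
Conditions: Pd(PPh3)4 (3 mol%), PhSO2Na (1.2 equiv), THF–MeOH, rt; then dilute HCl to pH 3, 0 °C; used at once
Reagents that add atoms: none
Why: Tsuji–Trost deallylation, in which zerovalent palladium ionises the allyl ester and the sulfinate captures the allyl group, a neutral ester cleavage that spares the vinylogous ester (which secondary amine scavengers could open).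

Step 6
Reactants: 10 2-[(2S)-2-(4-methoxyphenyl)-4-oxo-3,4-dihydro-2H-pyran-6-yl]acetic acid; 4 potassium methyl 2-(3-methylbut-2-en-1-yl)malonate
Product: 13 methyl 2-prenyl-3-oxo-4-[(S)-2-(4-methoxyphenyl)-4-oxo-2,3-dihydropyran-6-yl]butanoate (C2 of the butanoate as a mixture), via acyl imidazolide 11 (not isolated), via acylmalonic half ester 12 (not isolated)
Conditions: 10, CDI (1.1 equiv), THF, rt; add to 4 (2 equiv), MgCl2 (2 equiv), Et3N (2.5 equiv), MeCN, rt; cold 1 M HCl
Reagents that add atoms: none
Why: Masamune–Brooks homologation, in which imidazolide 11 C-acylates the magnesium enolate of the half ester and 12 loses CO2 to the beta-keto ester; the ring carbonyl oxygen cannot lactonise onto C7 because the vinylogous ester is locked s-trans in the ring, and triethylamine is too weak to remove C3–H.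

Step 7
Reactants: 13 methyl 2-prenyl-3-oxo-4-[(S)-2-(4-methoxyphenyl)-4-oxo-2,3-dihydropyran-6-yl]butanoate
Product: 15 (2S)-5,7-dihydroxy-2-(4-methoxyphenyl)-6-(3-methylbut-2-en-1-yl)chroman-4-one [(S)-5,7-dihydroxy-4'-methoxy-6-prenylflavanone], via trione tautomer 14 (not isolated)
Conditions: Mg(OMe)2 (4 equiv), MeOH, 25 to 45 °C, argon; then cold dilute HCl to pH 4
Reagents that add atoms: none
Why: Mg(OMe)2 removes the C6 and C8 protons and holds the enolates as chelates; the C8 enolate is a dienolate (O4–C4=C4a–C8a=C8) whose alpha carbon C4a adds to the ester carbonyl C5, methoxide leaves to give 14, and two enolisations give the aromatic ring. The closest known reaction type is the magnesium alkoxide-mediated Claisen cyclisation of 3,5,7-triketo esters and their pyranone-masked forms to acylphloroglucinols. Ring A closes in the 6-(enolexo)-exo-trig mode when counted for the C4=C4a enolate bond (the C8a=C8 bond of the same dienolate lies inside the new ring), which is geometrically easy. No stereocentre is created: C6 becomes aromatic and C2 is a spectator. The step needs the Claisen fold to win over the lactone and aldol folds, and the substrate secures this because O1 already occupies C8a (no free oxygen for pyrone formation), because an aldol of C6 onto C4 would put the C4a=C8a alkene at a bridgehead, and because prenyl on C6 between C5 and C7 fixes the 6-prenyl pattern. It also needs C2 to survive: C6–H and C8–H are far more acidic than C3–H, so with excess base the substrate sits as a polyanion in which C3 deprotonation and the retro-oxa-Michael opening it would start are disfavoured, while moderate temperature, a prompt mild quench and the absence of a 4'-hydroxyl protect the flavanone formed.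

Step 8
Reactants: 15 (2S)-5,7-dihydroxy-2-(4-methoxyphenyl)-6-(3-methylbut-2-en-1-yl)chroman-4-one
Product: 16 (2S)-2-(4-methoxyphenyl)-6-(3-methylbut-2-en-1-yl)-4-oxochroman-5,7-diyl diethyl dicarbonate
Conditions: ClCO2Et (3 equiv), Et3N (3.5 equiv), THF, 0 °C
Reagents that add atoms: ethyl chloroformate, CCOC(Cl)=O
Why: O-acylation of both phenols to aryl ethyl carbonates, in which the amine breaks the hydrogen bond of the chelated 5-OH, and the short exposure to a tertiary amine at 0 °C should not enolise C3.

Step 9
Reactants: 16 (2S)-2-(4-methoxyphenyl)-6-(3-methylbut-2-en-1-yl)-4-oxochroman-5,7-diyl diethyl dicarbonate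
Product: 20 (2S)-2-(4-methoxyphenyl)-6-(3-methylbut-2-en-1-yl)chroman-5,7-diol, via flavan-4-ol biscarbonate 17 (not isolated), via ortho-quinone methide 18 (not isolated), via flavan 7-carbonate 19 (not isolated)
Conditions: NaBH4 (8 equiv), THF–H2O, 0 °C to rt; then 2 M NaOH, rt; NH4Cl work-up, argon
Reagents that add atoms: none
Why: Borohydride deoxygenation of an ortho-acyl phenol carbonate: hydride reduces C4=O to 17, the new alkoxide takes over the neighbouring 5-carbonate and expels it as ethyl carbonate to give 18, a second hydride adds at C4 to give 19, and hydroxide then cleaves the remaining 7-carbonate, with C2 and the prenyl alkene untouched.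

Step 10
Reactants: 20 (2S)-2-(4-methoxyphenyl)-6-(3-methylbut-2-en-1-yl)chroman-5,7-diol
Product: 21 (2S)-5,7-dimethoxy-2-(4-methoxyphenyl)-6-(3-methylbut-2-en-1-yl)chroman (CNP0344770.1)
Conditions: MeI (excess), K2CO3, acetone, 50 °C
Reagents that add atoms: iodomethane, CI
Why: Williamson O-methylation of both phenoxides, where a weak carbonate base in an aprotic solvent favours O- over C-methylation, and the flavan has no carbonyl through which C2 could be lost.

**Compound list**

1 | dimethyl malonate | COC(=O)CC(=O)OC | starting material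
2 | prenyl bromide (1-bromo-3-methylbut-2-ene) | CC(C)=CCBr | starting material
3 | dimethyl 2-(3-methylbut-2-en-1-yl)malonate | COC(=O)C(CC=C(C)C)C(=O)OC | intermediate
4 | potassium methyl 2-(3-methylbut-2-en-1-yl)malonate (racemic) | COC(=O)C(CC=C(C)C)C(=O)[O-].[K+] | intermediate
5 | methyl 3-(4-methoxyphenyl)-3-oxopropanoate | COC(=O)CC(=O)c1ccc(OC)cc1 | starting material
6 | methyl (3S)-3-hydroxy-3-(4-methoxyphenyl)propanoate | COc1ccc([C@@H](O)CC(=O)OC)cc1 | intermediate
7 | allyl acetoacetate (prop-2-en-1-yl 3-oxobutanoate) | CC(=O)CC(=O)OCC=C | starting material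
8 | prop-2-en-1-yl (7S)-7-hydroxy-7-(4-methoxyphenyl)-3,5-dioxoheptanoate | COc1ccc([C@@H](O)CC(=O)CC(=O)CC(=O)OCC=C)cc1 | intermediate (not isolated)
9 | prop-2-en-1-yl 2-[(2S)-2-(4-methoxyphenyl)-4-oxo-3,4-dihydro-2H-pyran-6-yl]acetate | COc1ccc([C@@H]2CC(=O)C=C(CC(=O)OCC=C)O2)cc1 | intermediate
10 | 2-[(2S)-2-(4-methoxyphenyl)-4-oxo-3,4-dihydro-2H-pyran-6-yl]acetic acid | COc1ccc([C@@H]2CC(=O)C=C(CC(=O)O)O2)cc1 | intermediate
11 | 1-{2-[(2S)-2-(4-methoxyphenyl)-4-oxo-3,4-dihydro-2H-pyran-6-yl]acetyl}imidazole | COc1ccc([C@@H]2CC(=O)C=C(CC(=O)n3ccnc3)O2)cc1 | intermediate (not isolated)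
12 | 2-(methoxycarbonyl)-2-{2-[(2S)-2-(4-methoxyphenyl)-4-oxo-3,4-dihydro-2H-pyran-6-yl]acetyl}-5-methylhex-4-enoic acid (quaternary centre as a mixture) | COc1ccc([C@@H]2CC(=O)C=C(CC(=O)C(CC=C(C)C)(C(=O)OC)C(=O)O)O2)cc1 | intermediate (not isolated)
13 | methyl 2-prenyl-3-oxo-4-[(S)-2-(4-methoxyphenyl)-4-oxo-2,3-dihydropyran-6-yl]butanoate (centre between the carbonyls as a mixture) | COc1ccc([C@@H]2CC(=O)C=C(CC(=O)C(CC=C(C)C)C(=O)OC)O2)cc1 | intermediate
14 | (2S)-2-(4-methoxyphenyl)-6-(3-methylbut-2-en-1-yl)-2,3,4a,6-tetrahydrochromene-4,5,7-trione (C4a and C6 as mixtures; non-aromatic tautomer of 15) | COc1ccc([C@@H]2CC(=O)C3C(=O)C(CC=C(C)C)C(=O)C=C3O2)cc1 | intermediate (not isolated)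
15 | (2S)-5,7-dihydroxy-2-(4-methoxyphenyl)-6-(3-methylbut-2-en-1-yl)chroman-4-one [(S)-5,7-dihydroxy-4'-methoxy-6-prenylflavanone] | COc1ccc([C@@H]2CC(=O)c3c(cc(O)c(CC=C(C)C)c3O)O2)cc1 | intermediate
16 | (2S)-2-(4-methoxyphenyl)-6-(3-methylbut-2-en-1-yl)-4-oxochroman-5,7-diyl diethyl dicarbonate | COc1ccc([C@@H]2CC(=O)c3c(cc(OC(=O)OCC)c(CC=C(C)C)c3OC(=O)OCC)O2)cc1 | intermediate
17 | (2S)-4-hydroxy-2-(4-methoxyphenyl)-6-(3-methylbut-2-en-1-yl)chroman-5,7-diyl diethyl dicarbonate (C4 as a mixture) | COc1ccc([C@@H]2CC(O)c3c(cc(OC(=O)OCC)c(CC=C(C)C)c3OC(=O)OCC)O2)cc1 | intermediate (not isolated)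
18 | ethyl (2S)-2-(4-methoxyphenyl)-6-(3-methylbut-2-en-1-yl)-5-oxo-3,5-dihydro-2H-chromen-7-yl carbonate (ortho-quinone methide, C4=C4a and C5=O) | COc1ccc([C@@H]2CC=C3C(=O)C(CC=C(C)C)=C(OC(=O)OCC)C=C3O2)cc1 | intermediate (not isolated)
19 | ethyl (2S)-5-hydroxy-2-(4-methoxyphenyl)-6-(3-methylbut-2-en-1-yl)chroman-7-yl carbonate | COc1ccc([C@@H]2CCc3c(cc(OC(=O)OCC)c(CC=C(C)C)c3O)O2)cc1 | intermediate (not isolated)
20 | (2S)-2-(4-methoxyphenyl)-6-(3-methylbut-2-en-1-yl)chroman-5,7-diol | COc1ccc([C@@H]2CCc3c(cc(O)c(CC=C(C)C)c3O)O2)cc1 | intermediate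
21 | (2S)-5,7-dimethoxy-2-(4-methoxyphenyl)-6-(3-methylbut-2-en-1-yl)chroman (CNP0344770.1) | COc1ccc([C@@H]2CCc3c(cc(OC)c(CC=C(C)C)c3OC)O2)cc1 | target

**Step count and risks**

Total step count: 10. Longest linear sequence: 8 steps (5 to 21, steps 3 to 10); steps 1 and 2 form the branch that enters at step 6.

Steps most likely to fail:

1. Step 7 (key step). What may go wrong: reversible ring opening at C3 under methoxide, which would erode the configuration at C2, or failure of the chelated, enolised C5 ester to accept C4a so that retro-Claisen cleavage at C7 takes over. The fallback closes the same C4a–C5 bond through a neutral acylketene; it sets out from acid 10 and returns at 14 and hence 15. Commercial tert-butyl methyl malonate is alkylated with 2 (NaH, THF) to tert-butyl methyl 2-(3-methylbut-2-en-1-yl)malonate F1. KOH (1 equiv) in methanol cleaves only the methyl ester to potassium tert-butyl 2-(3-methylbut-2-en-1-yl)malonate F2. Imidazolide 11, made from 10 as in step 6, is coupled with F2 under the MgCl2/Et3N conditions to give, through the tert-butyl acylmalonic half ester F3, the tert-butyl beta-keto ester F4. Heating F4 in toluene at about 110 °C should expel tert-butanol to give acylketene F5. Its ketene carbon C5 is then captured by C4a (six-electron ring closure of the C7 enol form, as in ketene-based benzannulations), giving 14 and then 15 with no base present.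

2. Step 6. What may go wrong: loss of the imidazolide through its acidic C8–H (ketene formation and self-condensation) faster than attack by the hindered prenylmalonate, or decarboxylation of acid 10 before activation. The fallback makes C8 the nucleophile and decarboxylates last; it sets out from ester 9 (with salt 4) and returns at 13. Salt 4 with oxalyl chloride (CH2Cl2, cat. DMF) gives methyl 2-(chlorocarbonyl)-5-methylhex-4-enoate F6. The magnesium enolate of 9, formed at the doubly activated C8 with MgCl2 and Et3N, is C-acylated by F6 to the C8-acylated allyl ester F7. Pd(PPh3)4 with PhSO2Na removes the allyl group to give beta-keto acid F8, which should lose CO2 on mild acidification to give 13.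

3. Step 9. What may go wrong: hydrolysis of the hindered 5-carbonate before it can shift to the benzylic oxygen, so that reduction stops at the flavan-4-ol, or base-induced opening of the flavanone before hydride is delivered. The fallback reduces a hydrazone and avoids the quinone methide; it sets out from flavanone 15, bypasses 16, and returns at 20. Flavanone 15 with tosylhydrazide (EtOH, 60 °C) gives the flavanone tosylhydrazone F9. Catecholborane (CHCl3, 0 °C) followed by NaOAc·3H2O at reflux reduces the C=N bond, and loss of sulfinate and nitrogen leaves the C4 methylene (Caglioti-type reduction), giving 20. The trisubstituted prenyl alkene should not be hydroborated by catecholborane at this temperature.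

Further compounds
F1 | step 7 | tert-butyl methyl 2-(3-methylbut-2-en-1-yl)malonate | COC(=O)C(CC=C(C)C)C(=O)OC(C)(C)C
F2 | step 7 | potassium tert-butyl 2-(3-methylbut-2-en-1-yl)malonate | CC(C)=CCC(C(=O)[O-])C(=O)OC(C)(C)C.[K+]
F3 | step 7 | 2-(tert-butoxycarbonyl)-2-{2-[(2S)-2-(4-methoxyphenyl)-4-oxo-3,4-dihydro-2H-pyran-6-yl]acetyl}-5-methylhex-4-enoic acid | COc1ccc([C@@H]2CC(=O)C=C(CC(=O)C(CC=C(C)C)(C(=O)OC(C)(C)C)C(=O)O)O2)cc1
F4 | step 7 | tert-butyl 2-prenyl-3-oxo-4-[(S)-2-(4-methoxyphenyl)-4-oxo-2,3-dihydropyran-6-yl]butanoate | COc1ccc([C@@H]2CC(=O)C=C(CC(=O)C(CC=C(C)C)C(=O)OC(C)(C)C)O2)cc1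
F5 | step 7 | acylketene, (2S)-2-(4-methoxyphenyl)-6-[2-oxo-3-(oxomethylidene)-6-methylhept-5-en-1-yl]-2,3-dihydropyran-4-one | COc1ccc([C@@H]2CC(=O)C=C(CC(=O)C(CC=C(C)C)=C=O)O2)cc1
F6 | step 6 | methyl 2-(chlorocarbonyl)-5-methylhex-4-enoate | COC(=O)C(CC=C(C)C)C(Cl)=O
F7 | step 6 | 1-allyl 5-methyl 2-[(2S)-2-(4-methoxyphenyl)-4-oxo-3,4-dihydro-2H-pyran-6-yl]-3-oxo-4-(3-methylbut-2-en-1-yl)pentanedioate | COc1ccc([C@@H]2CC(=O)C=C(C(C(=O)OCC=C)C(=O)C(CC=C(C)C)C(=O)OC)O2)cc1
F8 | step 6 | 5-methoxy-2-[(2S)-2-(4-methoxyphenyl)-4-oxo-3,4-dihydro-2H-pyran-6-yl]-3,5-dioxo-4-(3-methylbut-2-en-1-yl)pentanoic acid | COc1ccc([C@@H]2CC(=O)C=C(C(C(=O)O)C(=O)C(CC=C(C)C)C(=O)OC)O2)cc1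
F9 | step 9 | tosylhydrazone of flavanone 15 | COc1ccc([C@@H]2CC(=NNS(=O)(=O)c3ccc(C)cc3)c3c(cc(O)c(CC=C(C)C)c3O)O2)cc1
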